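**Retrosynthetic overview**
- Target ⇐ global O‑demethylation of the hexameric pentadecamethyl ether monophenol; no ring is constructed, all six benzene rings are bought.
- All five diaryl ether bonds ⇐ metal‑free SNAr of a 2,6‑dioxygenated phenoxide on a fluorobenzaldehyde, instead of the usual Ullmann coupling of halo‑ and hydroxy‑polymethoxybenzenes.
- The formyl group is both the SNAr activator and the latent phenol: Baeyer–Villiger/Dakin oxidation turns it into the next nucleophile, so each ring costs two steps and no protecting‑group operations.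
- Only two electrophiles are needed: 4‑fluoro‑2,6‑dimethoxybenzaldehyde (rings B, D, F) and 6‑fluoro‑2,3,4‑trimethoxybenzaldehyde (rings C, E); the initiator is 2,4,6‑trimethoxyphenol (ring A).
- Rings are attached in the order A → B → C → D → E → F.

Assumption: the target has no stereocentre and no hindered axis (it is achiral), so "single enantiomer" is taken to mean the single constitution given.

Ring letters follow the target SMILES from left to right: A = terminal 2,4,6‑trioxygenated ring, F = terminal 3,4,5‑trioxygenated ring.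

Step 1
Reactants: 1 4-hydroxy-2,6-dimethoxybenzaldehyde
Product: 3 4-fluoro-2,6-dimethoxybenzaldehyde, via aryloxyimidazolium bifluoride 2 (not isolated)
Conditions: PhenoFluor (1.2 equiv), CsF (3 equiv), toluene, 110 °C, 20 h
Reagents that add atoms: PhenoFluor (1,3-bis(2,6-diisopropylphenyl)-2,2-difluoro-2,3-dihydro-1H-imidazole), CC(C)c1cccc(C(C)C)c1N1C=CN(c2c(C(C)C)cccc2C(C)C)C1(F)F; cesium fluoride (exchanging fluoride pool), [Cs+].[F-]
Why: Phenol deoxyfluorination: the phenol condenses with the reagent to a 2‑aryloxyimidazolium bifluoride, and fluoride then displaces the urea leaving group by concerted SNAr at a carbon para to CHO, the aldehyde being inert to this reagent; no stereocentre is formed.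

Step 2
Reactants: 4 2,3,4-trimethoxybenzaldehyde
Product: 8 6-fluoro-2,3,4-trimethoxybenzaldehyde, via lithium amino alkoxide 5 (not isolated), via C6-lithiated amino alkoxide 6 (not isolated), via fluorinated amino alkoxide 7 (not isolated)
Conditions: LiN(Me)CH2CH2NMe2 (from Me2NCH2CH2NHMe + n-BuLi), THF, −20 °C; n-BuLi (3 equiv), −20 °C, 24 h; NFSI (4 equiv), −78 °C → rt; H2O
Reagents that add atoms: NFSI (N-fluorobenzenesulfonimide), O=S(=O)(c1ccccc1)N(F)S(=O)(=O)c1ccccc1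
Why: Comins α‑amino‑alkoxide directed ortho‑lithiation followed by electrophilic fluorination: the in situ aminal alkoxide masks CHO and its chelating NMe2 arm directs n‑BuLi to C6, the only free ortho position, the aryllithium is fluorinated by NFSI, and water releases the aldehyde (the racemic aminal carbon is lost).

Step 3
Reactants: 9 2,4,6-trimethoxyphenol; 3 4-fluoro-2,6-dimethoxybenzaldehyde
Product: 10 2,6-dimethoxy-4-(2,4,6-trimethoxyphenoxy)benzaldehyde (A–B aldehyde)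
Conditions: Cs2CO3 (1.5 equiv), degassed DMSO, 100 °C, Ar, 12 h
Reagents that add atoms: none
Why: SNAr (addition–elimination): the electron‑rich cesium phenoxide attacks the C–F carbon para to CHO, the Meisenheimer charge is delocalised onto the formyl oxygen, and fluoride is by far the best leaving group on the ring.

Step 4
Reactants: 10 2,6-dimethoxy-4-(2,4,6-trimethoxyphenoxy)benzaldehyde
Product: 12 2,6-dimethoxy-4-(2,4,6-trimethoxyphenoxy)phenol (A–B phenol), via aryl formate 11 (not isolated)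
Conditions: mCPBA (1.3 equiv), CH2Cl2, 0 °C → rt; aq. Na2SO3/NaHCO3 wash; crude formate, K2CO3 (0.2 equiv), MeOH, rt, Ar
Reagents that add atoms: mCPBA (3-chloroperoxybenzoic acid), OOC(=O)c1cccc(Cl)c1
Why: Baeyer–Villiger (Dakin‑type) oxidation: the aryl group with two ortho and one para oxygen donors migrates in preference to H to give the aryl formate, which is methanolysed only after the peracid has been removed, so the electron‑rich phenol is not over‑oxidised.

Step 5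
Reactants: 12 2,6-dimethoxy-4-(2,4,6-trimethoxyphenoxy)phenol; 8 6-fluoro-2,3,4-trimethoxybenzaldehyde (1.5 equiv)
Product: 13 6-[2,6-dimethoxy-4-(2,4,6-trimethoxyphenoxy)phenoxy]-2,3,4-trimethoxybenzaldehyde (A–B–C aldehyde)
Conditions: Cs2CO3 (2 equiv), degassed DMSO, 130 °C, Ar, 24 h
Reagents that add atoms: none
Why: SNAr at a fluoride ortho to CHO: the fluorine has an H neighbour, so the site is accessible to the hindered 2,6‑dimethoxyphenoxide, and the ortho‑formyl group stabilises the Meisenheimer intermediate although the methoxy groups slow the reaction.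

Step 6
Reactants: 13 6-[2,6-dimethoxy-4-(2,4,6-trimethoxyphenoxy)phenoxy]-2,3,4-trimethoxybenzaldehyde
Product: 15 6-[2,6-dimethoxy-4-(2,4,6-trimethoxyphenoxy)phenoxy]-2,3,4-trimethoxyphenol (A–B–C phenol), via aryl formate 14 (not isolated)
Conditions: mCPBA (1.3 equiv), CH2Cl2, 0 °C → rt; aq. Na2SO3/NaHCO3 wash; crude formate, K2CO3 (0.2 equiv), MeOH, rt, Ar
Reagents that add atoms: mCPBA (3-chloroperoxybenzoic acid), OOC(=O)c1cccc(Cl)c1
Why: Baeyer–Villiger (Dakin‑type) oxidation: the migrating ring carries ortho‑OMe, ortho‑OAr and para‑OMe donors, so aryl migration to the formate is strongly favoured, and mild methanolysis frees the phenol that sits next to the A–B ether.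

Step 7
Reactants: 15 6-[2,6-dimethoxy-4-(2,4,6-trimethoxyphenoxy)phenoxy]-2,3,4-trimethoxyphenol; 3 4-fluoro-2,6-dimethoxybenzaldehyde (1.3 equiv)
Product: 16 4-{6-[2,6-dimethoxy-4-(2,4,6-trimethoxyphenoxy)phenoxy]-2,3,4-trimethoxyphenoxy}-2,6-dimethoxybenzaldehyde (A–B–C–D aldehyde)
Conditions: Cs2CO3 (1.5 equiv), degassed DMSO, 110 °C, Ar, 16 h
Reagents that add atoms: none
Why: SNAr as in step 3: the para‑formyl fluoride has two H neighbours, so even the 2‑aryloxy‑6‑methoxyphenoxide can add, and the neighbouring B ring is too electron‑rich for a competing Smiles rearrangement.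

Step 8
Reactants: 16 4-{6-[2,6-dimethoxy-4-(2,4,6-trimethoxyphenoxy)phenoxy]-2,3,4-trimethoxyphenoxy}-2,6-dimethoxybenzaldehyde
Product: 18 4-{6-[2,6-dimethoxy-4-(2,4,6-trimethoxyphenoxy)phenoxy]-2,3,4-trimethoxyphenoxy}-2,6-dimethoxyphenol (A–B–C–D phenol), via aryl formate 17 (not isolated)
Conditions: mCPBA (1.3 equiv), CH2Cl2, 0 °C → rt; aq. Na2SO3/NaHCO3 wash; crude formate, K2CO3 (0.2 equiv), MeOH, rt, Ar
Reagents that add atoms: mCPBA (3-chloroperoxybenzoic acid), OOC(=O)c1cccc(Cl)c1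
Why: Baeyer–Villiger (Dakin‑type) oxidation of a 2,6‑dimethoxy‑4‑aryloxybenzaldehyde, the same electronic situation as in step 4, gives the formate and then the flanked phenol.

Step 9
Reactants: 18 4-{6-[2,6-dimethoxy-4-(2,4,6-trimethoxyphenoxy)phenoxy]-2,3,4-trimethoxyphenoxy}-2,6-dimethoxyphenol; 8 6-fluoro-2,3,4-trimethoxybenzaldehyde (1.5 equiv)
Product: 19 6-(4-{6-[2,6-dimethoxy-4-(2,4,6-trimethoxyphenoxy)phenoxy]-2,3,4-trimethoxyphenoxy}-2,6-dimethoxyphenoxy)-2,3,4-trimethoxybenzaldehyde (A–B–C–D–E aldehyde)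
Conditions: Cs2CO3 (2 equiv), degassed DMSO, 130 °C, Ar, 24 h
Reagents that add atoms: none
Why: SNAr at the ortho‑formyl fluoride, a repeat of step 5 with the same 2,6‑dimethoxy‑4‑aryloxyphenoxide type of nucleophile.

Step 10
Reactants: 19 6-(4-{6-[2,6-dimethoxy-4-(2,4,6-trimethoxyphenoxy)phenoxy]-2,3,4-trimethoxyphenoxy}-2,6-dimethoxyphenoxy)-2,3,4-trimethoxybenzaldehyde
Product: 21 6-(4-{6-[2,6-dimethoxy-4-(2,4,6-trimethoxyphenoxy)phenoxy]-2,3,4-trimethoxyphenoxy}-2,6-dimethoxyphenoxy)-2,3,4-trimethoxyphenol (A–B–C–D–E phenol), via aryl formate 20 (not isolated)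
Conditions: mCPBA (1.3 equiv), CH2Cl2, 0 °C → rt; aq. Na2SO3/NaHCO3 wash; crude formate, K2CO3 (0.2 equiv), MeOH, rt, Ar
Reagents that add atoms: mCPBA (3-chloroperoxybenzoic acid), OOC(=O)c1cccc(Cl)c1
Why: Baeyer–Villiger (Dakin‑type) oxidation, a repeat of step 6 on the same tri‑donor‑substituted benzaldehyde type.

Step 11
Reactants: 21 6-(4-{6-[2,6-dimethoxy-4-(2,4,6-trimethoxyphenoxy)phenoxy]-2,3,4-trimethoxyphenoxy}-2,6-dimethoxyphenoxy)-2,3,4-trimethoxyphenol; 3 4-fluoro-2,6-dimethoxybenzaldehyde (1.5 equiv)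
Product: 22 4-[6-(4-{6-[2,6-dimethoxy-4-(2,4,6-trimethoxyphenoxy)phenoxy]-2,3,4-trimethoxyphenoxy}-2,6-dimethoxyphenoxy)-2,3,4-trimethoxyphenoxy]-2,6-dimethoxybenzaldehyde (A–B–C–D–E–F aldehyde)
Conditions: Cs2CO3 (1.5 equiv), degassed DMSO, 120 °C, Ar, 24 h
Reagents that add atoms: none
Why: SNAr at the para‑formyl fluoride, a repeat of step 7, which installs the last ring with its future 4‑OH still masked as CHO.

Step 12
Reactants: 22 4-[6-(4-{6-[2,6-dimethoxy-4-(2,4,6-trimethoxyphenoxy)phenoxy]-2,3,4-trimethoxyphenoxy}-2,6-dimethoxyphenoxy)-2,3,4-trimethoxyphenoxy]-2,6-dimethoxybenzaldehyde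
Product: 24 4-[6-(4-{6-[2,6-dimethoxy-4-(2,4,6-trimethoxyphenoxy)phenoxy]-2,3,4-trimethoxyphenoxy}-2,6-dimethoxyphenoxy)-2,3,4-trimethoxyphenoxy]-2,6-dimethoxyphenol (hexamer pentadecamethyl ether), via aryl formate 23 (not isolated)
Conditions: mCPBA (1.3 equiv), CH2Cl2, 0 °C → rt; aq. Na2SO3/NaHCO3 wash; crude formate, K2CO3 (0.2 equiv), MeOH, rt, Ar
Reagents that add atoms: mCPBA (3-chloroperoxybenzoic acid), OOC(=O)c1cccc(Cl)c1
Why: Baeyer–Villiger (Dakin‑type) oxidation as in step 4 converts the last formyl group into the central OH of the 3,4,5‑trioxygenated F ring.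

Step 13
Reactants: 24 4-[6-(4-{6-[2,6-dimethoxy-4-(2,4,6-trimethoxyphenoxy)phenoxy]-2,3,4-trimethoxyphenoxy}-2,6-dimethoxyphenoxy)-2,3,4-trimethoxyphenoxy]-2,6-dimethoxyphenol
Product: 26 target CNP0114537.0 (hexadecaphenol), via dibromoboryl ether 25 (not isolated)
Conditions: BBr3 (45 equiv), CH2Cl2, −78 °C → rt, 36 h; H2O, 0 °C; Sephadex LH-20 (MeOH) under Ar
Reagents that add atoms: none
Why: Lewis‑acid O‑demethylation: BBr3 coordinates each methoxy oxygen and bromide removes the methyl group by SN2 as MeBr, while the diaryl ether C–O bonds (both carbons sp2) are inert, and hydrolysis of the aryl borates frees all sixteen hydroxyls.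

**Compound list**
1 | 4-hydroxy-2,6-dimethoxybenzaldehyde | O=Cc1c(OC)cc(O)cc1OC | starting material
2 | 2-(4-formyl-3,5-dimethoxyphenoxy)-1,3-bis(2,6-diisopropylphenyl)imidazolium hydrogen difluoride | O=Cc1c(OC)cc(Oc2n(-c3c(C(C)C)cccc3C(C)C)cc[n+]2-c2c(C(C)C)cccc2C(C)C)cc1OC.F.[F-] | intermediate
3 | 4-fluoro-2,6-dimethoxybenzaldehyde | O=Cc1c(OC)cc(F)cc1OC | intermediate
4 | 2,3,4-trimethoxybenzaldehyde | O=Cc1ccc(OC)c(OC)c1OC | starting material
5 | lithium α-[N-methyl-N-(2-dimethylaminoethyl)amino]-2,3,4-trimethoxybenzyl alkoxide (racemic) | [Li+].[O-]C(N(C)CCN(C)C)c1ccc(OC)c(OC)c1OC | intermediate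
6 | C6-lithiated derivative of 5 (racemic) | [Li+].[O-]C(N(C)CCN(C)C)c1c([Li])cc(OC)c(OC)c1OC | intermediate
7 | lithium α-amino alkoxide of 6-fluoro-2,3,4-trimethoxybenzaldehyde (racemic) | [Li+].[O-]C(N(C)CCN(C)C)c1c(F)cc(OC)c(OC)c1OC | intermediate
8 | 6-fluoro-2,3,4-trimethoxybenzaldehyde | O=Cc1c(F)cc(OC)c(OC)c1OC | intermediate
9 | 2,4,6-trimethoxyphenol | COc1cc(OC)c(O)c(OC)c1 | starting material
10 | 2,6-dimethoxy-4-(2,4,6-trimethoxyphenoxy)benzaldehyde | O=Cc1c(OC)cc(Oc2c(OC)cc(OC)cc2OC)cc1OC | intermediate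
11 | 2,6-dimethoxy-4-(2,4,6-trimethoxyphenoxy)phenyl formate | O=COc1c(OC)cc(Oc2c(OC)cc(OC)cc2OC)cc1OC | intermediate
12 | 2,6-dimethoxy-4-(2,4,6-trimethoxyphenoxy)phenol | Oc1c(OC)cc(Oc2c(OC)cc(OC)cc2OC)cc1OC | intermediate
13 | 6-[2,6-dimethoxy-4-(2,4,6-trimethoxyphenoxy)phenoxy]-2,3,4-trimethoxybenzaldehyde | O=Cc1c(Oc2c(OC)cc(Oc3c(OC)cc(OC)cc3OC)cc2OC)cc(OC)c(OC)c1OC | intermediate
14 | formate ester of 15 | O=COc1c(Oc2c(OC)cc(Oc3c(OC)cc(OC)cc3OC)cc2OC)cc(OC)c(OC)c1OC | intermediate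
15 | 6-[2,6-dimethoxy-4-(2,4,6-trimethoxyphenoxy)phenoxy]-2,3,4-trimethoxyphenol | Oc1c(Oc2c(OC)cc(Oc3c(OC)cc(OC)cc3OC)cc2OC)cc(OC)c(OC)c1OC | intermediate
16 | 4-{6-[2,6-dimethoxy-4-(2,4,6-trimethoxyphenoxy)phenoxy]-2,3,4-trimethoxyphenoxy}-2,6-dimethoxybenzaldehyde | O=Cc1c(OC)cc(Oc2c(Oc3c(OC)cc(Oc4c(OC)cc(OC)cc4OC)cc3OC)cc(OC)c(OC)c2OC)cc1OC | intermediate
17 | formate ester of 18 | O=COc1c(OC)cc(Oc2c(Oc3c(OC)cc(Oc4c(OC)cc(OC)cc4OC)cc3OC)cc(OC)c(OC)c2OC)cc1OC | intermediate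
18 | 4-{6-[2,6-dimethoxy-4-(2,4,6-trimethoxyphenoxy)phenoxy]-2,3,4-trimethoxyphenoxy}-2,6-dimethoxyphenol | Oc1c(OC)cc(Oc2c(Oc3c(OC)cc(Oc4c(OC)cc(OC)cc4OC)cc3OC)cc(OC)c(OC)c2OC)cc1OC | intermediate
19 | 6-(4-{6-[2,6-dimethoxy-4-(2,4,6-trimethoxyphenoxy)phenoxy]-2,3,4-trimethoxyphenoxy}-2,6-dimethoxyphenoxy)-2,3,4-trimethoxybenzaldehyde | O=Cc1c(Oc2c(OC)cc(Oc3c(Oc4c(OC)cc(Oc5c(OC)cc(OC)cc5OC)cc4OC)cc(OC)c(OC)c3OC)cc2OC)cc(OC)c(OC)c1OC | intermediate
20 | formate ester of 21 | O=COc1c(Oc2c(OC)cc(Oc3c(Oc4c(OC)cc(Oc5c(OC)cc(OC)cc5OC)cc4OC)cc(OC)c(OC)c3OC)cc2OC)cc(OC)c(OC)c1OC | intermediate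
21 | 6-(4-{6-[2,6-dimethoxy-4-(2,4,6-trimethoxyphenoxy)phenoxy]-2,3,4-trimethoxyphenoxy}-2,6-dimethoxyphenoxy)-2,3,4-trimethoxyphenol | Oc1c(Oc2c(OC)cc(Oc3c(Oc4c(OC)cc(Oc5c(OC)cc(OC)cc5OC)cc4OC)cc(OC)c(OC)c3OC)cc2OC)cc(OC)c(OC)c1OC | intermediate
22 | 4-[6-(4-{6-[2,6-dimethoxy-4-(2,4,6-trimethoxyphenoxy)phenoxy]-2,3,4-trimethoxyphenoxy}-2,6-dimethoxyphenoxy)-2,3,4-trimethoxyphenoxy]-2,6-dimethoxybenzaldehyde | O=Cc1c(OC)cc(Oc2c(Oc3c(OC)cc(Oc4c(Oc5c(OC)cc(Oc6c(OC)cc(OC)cc6OC)cc5OC)cc(OC)c(OC)c4OC)cc3OC)cc(OC)c(OC)c2OC)cc1OC | intermediate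
23 | formate ester of 24 | O=COc1c(OC)cc(Oc2c(Oc3c(OC)cc(Oc4c(Oc5c(OC)cc(Oc6c(OC)cc(OC)cc6OC)cc5OC)cc(OC)c(OC)c4OC)cc3OC)cc(OC)c(OC)c2OC)cc1OC | intermediate
24 | 4-[6-(4-{6-[2,6-dimethoxy-4-(2,4,6-trimethoxyphenoxy)phenoxy]-2,3,4-trimethoxyphenoxy}-2,6-dimethoxyphenoxy)-2,3,4-trimethoxyphenoxy]-2,6-dimethoxyphenol | Oc1c(OC)cc(Oc2c(Oc3c(OC)cc(Oc4c(Oc5c(OC)cc(Oc6c(OC)cc(OC)cc6OC)cc5OC)cc(OC)c(OC)c4OC)cc3OC)cc(OC)c(OC)c2OC)cc1OC | intermediate
25 | hexadecakis(dibromoboryl) ether of the target (idealised borate intermediate) | BrB(Br)Oc1c(OB(Br)Br)cc(Oc2c(Oc3c(OB(Br)Br)cc(Oc4c(Oc5c(OB(Br)Br)cc(Oc6c(OB(Br)Br)cc(OB(Br)Br)cc6OB(Br)Br)cc5OB(Br)Br)cc(OB(Br)Br)c(OB(Br)Br)c4OB(Br)Br)cc3OB(Br)Br)cc(OB(Br)Br)c(OB(Br)Br)c2OB(Br)Br)cc1OB(Br)Br | intermediate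
26 | CNP0114537.0 (achiral hexameric polyphenol) | Oc1cc(O)c(Oc2cc(O)c(Oc3cc(O)c(O)c(O)c3Oc3cc(O)c(Oc4cc(O)c(O)c(O)c4Oc4cc(O)c(O)c(O)c4)c(O)c3)c(O)c2)c(O)c1 | target

**Totals**
Total step count: 13.
Longest linear sequence: 12 steps (1 → 3 → 10 → 12 → 13 → 15 → 16 → 18 → 19 → 21 → 22 → 24 → 26; steps 1 and 3–13).

**Three steps most likely to fail**

Step 5 (the same problem would recur in step 9). The fluoride of 8 is para to one methoxy group and the formyl group is cross‑conjugated with two others, so the ring is a weak SNAr acceptor, and the nucleophile is a 2,6‑disubstituted phenoxide. The likely failure is no conversion, or methyl transfer at 130 °C. The fallback replaces SNAr by a copper‑catalysed Ullmann‑type coupling. It sets out from the C6‑lithiated amino alkoxide 6 (made from 4 exactly as in step 2) and from phenol 12. Compound 6 is quenched with 1,2‑dibromotetrachloroethane instead of NFSI to give the lithium α‑amino alkoxide of 6‑bromo‑2,3,4‑trimethoxybenzaldehyde F1, which on aqueous work‑up releases 6‑bromo‑2,3,4‑trimethoxybenzaldehyde F2. F2 is then coupled with 12 (CuI 10 mol%, picolinic acid 20 mol%, Cs2CO3, DMSO, 90 °C), the ortho‑formyl group assisting oxidative addition. The product is aldehyde 13, where the route resumes at step 6; the same change turns 18 into 19.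

Step 11 (the same remedy applies to steps 3 and 7). The nucleophile 21 is a large, doubly ortho‑substituted phenoxide, and the electrophile 3 is deactivated by two methoxy groups conjugated with its formyl group. On precious late material a sluggish reaction at 120 °C invites decomposition. The fallback replaces SNAr by a palladium‑catalysed C–O cross‑coupling. It sets out from phenol 1 and from 21. Compound 1 is triflated (Tf2O, pyridine, CH2Cl2, 0 °C) to 4‑formyl‑3,5‑dimethoxyphenyl trifluoromethanesulfonate F3. F3 is coupled with 21 (Pd(OAc)2, t‑BuXPhos, K3PO4, toluene, 100 °C), reductive elimination being helped by the electron‑poor aryl group on palladium. The product is aldehyde 22, where the route resumes at step 12.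

Step 13. Fifteen methyl ethers must all be cleaved, and the product, with three pyrogallol‑type rings, oxidises readily in air and is hard to purify free of partly methylated material. The fallback is a derivatise–purify–release sequence. It sets out from 24, which is treated with BBr3 as in step 13. After the aqueous quench the crude, dried polyphenol is not purified but peracetylated (Ac2O, pyridine, DMAP, rt) to the hexadecaacetate of the target F4. F4 is air‑stable and chromatographable on silica, and its acetate count by NMR proves complete demethylation. Acid methanolysis of F4 (HCl generated from AcCl in MeOH, 40 °C, Ar), followed by evaporation, returns to the target 26.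

**Further compounds**
F1 | step 5 | lithium α-amino alkoxide of 6-bromo-2,3,4-trimethoxybenzaldehyde (racemic) | [Li+].[O-]C(N(C)CCN(C)C)c1c(Br)cc(OC)c(OC)c1OC
F2 | step 5 | 6-bromo-2,3,4-trimethoxybenzaldehyde | O=Cc1c(Br)cc(OC)c(OC)c1OC
F3 | step 11 | 4-formyl-3,5-dimethoxyphenyl trifluoromethanesulfonate | O=Cc1c(OC)cc(OS(=O)(=O)C(F)(F)F)cc1OC
F4 | step 13 | hexadecaacetate of the target | CC(=O)Oc1cc(OC(C)=O)c(Oc2cc(OC(C)=O)c(Oc3cc(OC(C)=O)c(OC(C)=O)c(OC(C)=O)c3Oc3cc(OC(C)=O)c(Oc4cc(OC(C)=O)c(OC(C)=O)c(OC(C)=O)c4Oc4cc(OC(C)=O)c(OC(C)=O)c(OC(C)=O)c4)c(OC(C)=O)c3)c(OC(C)=O)c2)c(OC(C)=O)c1
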